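The runs come from a simulation for an exercise.

The charge of substrate rose from 0.034 M in violet to 0.075 M in amber, yet at 6.00 h the two percentages differed by 6 percentage points, with a scatter of 2 points per reading.

| flask | substrate | gas phase | remark | time |
|---|---|---|---|---|
| violet | 0.034 M | 6 mM (held) | run made earlier |  |
| amber | 0.075 M | 6 mM (held) | run made earlier |  |
| flask | 0.050 M | 6.0 mM (held) |  | 6.0 h |

- violet (time / h: target / %): 0.500: 7; 0.833: 13; 1.50: 21; 3.00: 31; 6.00: 49
- amber (time / h: target / %): 1.33: 14; 2.50: 29; 4.00: 39; 5.00: 43; 6.00: 43

(scatter of a reading: 2 percentage points)

- target at 6.0 h, in percent of the substrate charged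
- the change that raises the amount of target at 6.0 h, in percent of the substrate charged most ("none" if none brings more than 2 percentage points) (north-west / east / none)
- amount of target at 6.0 h, in percent of the substrate charged, after north-west

- at the start none of the gas phase is in solution

- north-west: doubling the saturation concentration of gas phase, all else as stated
- east: doubling the transfer coefficient of the gas phase, all else as stated

So I made percent independent of the charge the zero of my scale: two first-order paths out of the substrate, one to target, one elsewhere. Violet's 31% at 3.00 h and the mean 46.0% at 6.00 h gave a bending time τ = 4.13 h. They also gave t_f = 6.88 h, the time to convert the whole charge at the starting slope. The loss time followed from 1/t_l = 1/τ − 1/t_f: t_l = 10.3 h. Their ratio, the selectivity factor S = t_l/t_f, is 1.50, so my curve ends at the ceiling C = S/(1+S) = 60.1%.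

At 6.0 h my curve returned that mean, 46.0%, by construction. Violet's first reading gave 7.14 h for t_f, close to the 6.88 h above, so I saw no lag within the scatter and expected little from east. Assuming that north-west, the doubled saturation concentration of gas phase, doubled the formation rate, I reckoned 67.7%. The forecast said 46%, north-west and 55%, the last “where formation meets loss”.

    gas phase ⇌ dissolved gas, rate k1*(csat - [dissolved gas]) (kL = 128 /h)
    substrate + dissolved gas → target (k = 25.7 /M/h)
    substrate → side product (k = 0.0981 /h)
    dissolved gas → decomposed reagent (k = 0.0615 /h)

The flask gave 47.4%, north-west as best change and 69.0% after it, while east gained 0.13 points. This flask had not come to rest: 22.1% of the substrate remained at 6.00 h, which at C means 13 points more target. At 60.0 h target read 60.9%, up 14 points, with substrate at 0%. For the neighbour read at 25 h, S gave 60.0%; it held 60.8%, with 0.18% of its substrate left.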